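**Strategy**

The 3,6-dihydro-2H-pyran ring (O1, C2–C6) is opened at C2–C3. With the acrylate α-carbon taken back to a carboxyl carbon, the array carboxyl–C2–C3–C4=C5 is a γ,δ-unsaturated acid, a Claisen retron whose allylic oxygen must sit on C5; since C5 is already linked to O1 through C6, the precursor is a 6-vinyl-1,4-dioxan-2-one, a temporary lactone ring. Its silyl ketene acetal undergoes an Ireland–Claisen shift that forms C2–C3, closes the dihydropyran, places the C4=C5 alkene and sets C2 by chirality transfer from a quaternary carbinol centre made by Sharpless epoxidation. The carboxyl is then converted into the acrylic acid.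

Key step: step 6

Remarks on the chemistry:
- Ring numbering is O1, C2 (the stereocentre, R in the target), C3, C4, C5 (bearing the side chain), C6.
- "Homofarnesyl" means (3E,7E)-4,8,12-trimethyltrideca-3,7,11-trien-1-yl.
- (2E,6E)-Farnesyl bromide is taken as the commercial source of the side chain.
- The free hydroxyl of 5 is assumed to be tolerated in step 3 when excess ylide is used; it is only deprotonated.

**Route**

Step 1
Reactants: 1 2-methylprop-2-en-1-ol; 2 (2E,6E)-farnesyl bromide
Product: 4 (5E,9E)-6,10,14-trimethyl-2-methylidenepentadeca-5,9,13-trien-1-ol, via dilithiated methallyl alcohol 3 (not isolated)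
Conditions: n-BuLi (2.2 equiv), TMEDA, Et2O/hexane, 0 °C → rt; then 2, THF, −78 °C → rt; H2O
Reagents that add atoms: none
Why: Alkylation of the O,C-dilithiated allylic alcohol, an allyl-lithium with two equivalent CH2 termini, by SN2 displacement at the primary allylic bromide, which leaves both E-alkenes of 2 untouched.

Step 2
Reactants: 4 (5E,9E)-6,10,14-trimethyl-2-methylidenepentadeca-5,9,13-trien-1-ol
Product: 5 [(2S)-2-homofarnesyloxiran-2-yl]methanol
Conditions: Ti(OiPr)4 (10 mol %), L-(+)-diethyl tartrate (12 mol %), t-BuOOH (in decane), 4 Å MS, CH2Cl2, −20 °C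
Reagents that add atoms: tert-butyl hydroperoxide, CC(C)(C)OO
Why: Sharpless asymmetric epoxidation, in which the titanium tartrate binds the allylic hydroxyl so that only the 1,1-disubstituted allylic alkene reacts, and L-(+)-tartrate should deliver oxygen to the face that gives the (S)-epoxide (the same facial sense that gives (2S)-epoxides from other primary allylic alcohols).

Step 3
Reactants: 5 [(2S)-2-homofarnesyloxiran-2-yl]methanol
Product: 6 (2R,5E,9E)-2-ethenyl-6,10,14-trimethylpentadeca-5,9,13-triene-1,2-diol
Conditions: Me3S+ I− (5 equiv), n-BuLi (4.8 equiv), THF, −10 °C → rt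
Reagents that add atoms: trimethylsulfonium iodide, C[S+](C)C.[I-]
Why: One-carbon homologation of a terminal epoxide to an allylic alcohol with dimethylsulfonium methylide (attack at the epoxide CH2, then loss of dimethyl sulfide), which does not touch the quaternary centre, so its descriptor changes from S to R only through the CIP priorities; any Payne isomerisation of the alkoxide is degenerate.

Step 4
Reactants: 6 (2R,5E,9E)-2-ethenyl-6,10,14-trimethylpentadeca-5,9,13-triene-1,2-diol; 7 bromoacetic acid
Product: 8 2-{[(2R,5E,9E)-2-ethenyl-2-hydroxy-6,10,14-trimethylpentadeca-5,9,13-trien-1-yl]oxy}acetic acid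
Conditions: NaH (3.2 equiv), THF, 0 → 50 °C; cold 0.5 M HCl to pH 3
Reagents that add atoms: none
Why: Williamson etherification of sodium bromoacetate, which should occur at the unhindered primary alkoxide and not at the tertiary allylic one, under basic conditions that spare the polyene.

Step 5
Reactants: 8 2-{[(2R,5E,9E)-2-ethenyl-2-hydroxy-6,10,14-trimethylpentadeca-5,9,13-trien-1-yl]oxy}acetic acid
Product: 9 (6R)-6-ethenyl-6-homofarnesyl-1,4-dioxan-2-one
Conditions: DCC, DMAP (cat.), CH2Cl2, 0 °C → rt
Reagents that add atoms: none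
Why: Steglich lactonisation to a six-membered ring under neutral conditions, chosen because acid would ionise the tertiary allylic alcohol and cyclise the polyene; the stereocentre is not involved.

Step 6
Reactants: 9 (6R)-6-ethenyl-6-homofarnesyl-1,4-dioxan-2-one
Product: 12 (2R)-5-homofarnesyl-3,6-dihydro-2H-pyran-2-carboxylic acid, via silyl ketene acetal 10 (not isolated), via trimethylsilyl ester 11 (not isolated)
Conditions: LiHMDS, TMSCl/Et3N, THF, −78 °C → rt; PhMe, 110 °C; H2O work-up
Reagents that add atoms: none
Why: Deprotonation at the only α-CH2 of the lactone with in-situ O-silylation gives ketene acetal 10, which undergoes a concerted [3,3]-sigmatropic shift: the ketene-acetal carbon (future C2) bonds to the terminal vinyl carbon (future C3) while the tertiary allylic C–O bond of the lactone breaks. This is the Ireland–Claisen rearrangement of a 6-alkenyl-1,4-dioxan-2-one, a known entry to 3,6-dihydro-2H-pyran-2-carboxylic acids. The dihydropyran closes pericyclically through a boat-like, bicyclo[2.2.2]octane-shaped transition state with the vinyl group axial over the ketene acetal, and the temporary dioxanone ring is opened in the same event. The new stereocentre C2 is set by chirality transfer from the quaternary carbinol carbon, because the vinyl group can reach only the face of the ketene acetal on its own side of the ring, so (6R)-9 should give (2R)-12 while the old centre becomes the sp2 carbon C5. No external selectivity is needed: there is one enolisable position and one possible [3,3] path, and the ring fixes both the position and the cis geometry of the new trisubstituted C4=C5 alkene. The internal TMSCl quench keeps the lithium enolate from fragmenting to a ketene or condensing with the lactone.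

Step 7
Reactants: 12 (2R)-5-homofarnesyl-3,6-dihydro-2H-pyran-2-carboxylic acid
Product: 14 1-[(2R)-5-homofarnesyl-3,6-dihydro-2H-pyran-2-yl]ethan-1-one, via dilithium gem-diolate 13 (not isolated)
Conditions: MeLi (2.2 equiv), THF, −78 → 0 °C; inverse quench into ice-cold H2O
Reagents that add atoms: methyllithium, [Li]C
Why: Addition of methyllithium to the lithium carboxylate gives a chelated gem-diolate that collapses to the methyl ketone only on quench, so over-addition is avoided and C2 is not deprotonated.

Step 8
Reactants: 14 1-[(2R)-5-homofarnesyl-3,6-dihydro-2H-pyran-2-yl]ethan-1-one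
Product: 16 1-[(2R)-5-homofarnesyl-3,6-dihydro-2H-pyran-2-yl]ethenyl trifluoromethanesulfonate, via potassium enolate 15 (not isolated)
Conditions: KHMDS, THF, −78 °C; PhNTf2, −78 → 0 °C
Reagents that add atoms: N-phenyl-bis(trifluoromethanesulfonimide), O=S(=O)(N(c1ccccc1)S(=O)(=O)C(F)(F)F)C(F)(F)F
Why: Kinetic deprotonation with a bulky amide base at −78 °C should take place at the methyl group and not at the hindered α-alkoxy methine C2, and O-triflation of the terminal enolate gives the 1,1-disubstituted enol triflate with C2 intact.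

Step 9
Reactants: 16 1-[(2R)-5-homofarnesyl-3,6-dihydro-2H-pyran-2-yl]ethenyl trifluoromethanesulfonate
Product: 17 2-[(2R)-5-homofarnesyl-3,6-dihydro-2H-pyran-2-yl]prop-2-enoic acid
Conditions: Pd(OAc)2 (5 mol %), dppf, CO (1 atm), Et3N, DMF/H2O, 50 °C; acidic work-up
Reagents that add atoms: carbon monoxide, [C-]#[O+]; water, O
Why: Palladium-catalysed hydroxycarbonylation of an enol triflate (oxidative addition, CO insertion, hydrolysis of the acyl-palladium) installs the carboxyl on the vinyl carbon without touching C2 or the isolated trisubstituted alkenes.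

**Compound list**

1 | 2-methylprop-2-en-1-ol (methallyl alcohol) | C=C(C)CO | starting material
2 | (2E,6E)-farnesyl bromide | BrC/C=C(\C)CC/C=C(\C)CCC=C(C)C | starting material
3 | dilithiated methallyl alcohol (lithium 2-(lithiomethyl)prop-2-en-1-olate), not isolated | [Li]CC(=C)CO[Li] | intermediate
4 | (5E,9E)-6,10,14-trimethyl-2-methylidenepentadeca-5,9,13-trien-1-ol | C=C(CO)CC/C=C(\C)CC/C=C(\C)CCC=C(C)C | intermediate
5 | [(2S)-2-homofarnesyloxiran-2-yl]methanol | OC[C@@]1(CC/C=C(\C)CC/C=C(\C)CCC=C(C)C)CO1 | intermediate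
6 | (2R,5E,9E)-2-ethenyl-6,10,14-trimethylpentadeca-5,9,13-triene-1,2-diol | C=C[C@@](O)(CO)CC/C=C(\C)CC/C=C(\C)CCC=C(C)C | intermediate
7 | bromoacetic acid | OC(=O)CBr | starting material
8 | 2-{[(2R,5E,9E)-2-ethenyl-2-hydroxy-6,10,14-trimethylpentadeca-5,9,13-trien-1-yl]oxy}acetic acid | C=C[C@@](O)(COCC(=O)O)CC/C=C(\C)CC/C=C(\C)CCC=C(C)C | intermediate
9 | (6R)-6-ethenyl-6-homofarnesyl-1,4-dioxan-2-one | C=C[C@]1(CC/C=C(\C)CC/C=C(\C)CCC=C(C)C)COCC(=O)O1 | intermediate
10 | silyl ketene acetal, trimethyl{[(2R)-2-ethenyl-2-homofarnesyl-2,3-dihydro-1,4-dioxin-6-yl]oxy}silane, not isolated | C=C[C@]1(CC/C=C(\C)CC/C=C(\C)CCC=C(C)C)COC=C(O[Si](C)(C)C)O1 | intermediate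
11 | trimethylsilyl (2R)-5-homofarnesyl-3,6-dihydro-2H-pyran-2-carboxylate, not isolated | C[Si](C)(C)OC(=O)[C@H]1CC=C(CC/C=C(\C)CC/C=C(\C)CCC=C(C)C)CO1 | intermediate
12 | (2R)-5-homofarnesyl-3,6-dihydro-2H-pyran-2-carboxylic acid | OC(=O)[C@H]1CC=C(CC/C=C(\C)CC/C=C(\C)CCC=C(C)C)CO1 | intermediate
13 | dilithium 1-[(2R)-5-homofarnesyl-3,6-dihydro-2H-pyran-2-yl]ethane-1,1-diolate, not isolated | CC(O[Li])(O[Li])[C@H]1CC=C(CC/C=C(\C)CC/C=C(\C)CCC=C(C)C)CO1 | intermediate
14 | 1-[(2R)-5-homofarnesyl-3,6-dihydro-2H-pyran-2-yl]ethan-1-one | CC(=O)[C@H]1CC=C(CC/C=C(\C)CC/C=C(\C)CCC=C(C)C)CO1 | intermediate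
15 | potassium 1-[(2R)-5-homofarnesyl-3,6-dihydro-2H-pyran-2-yl]ethen-1-olate, not isolated | C=C(O[K])[C@H]1CC=C(CC/C=C(\C)CC/C=C(\C)CCC=C(C)C)CO1 | intermediate
16 | 1-[(2R)-5-homofarnesyl-3,6-dihydro-2H-pyran-2-yl]ethenyl trifluoromethanesulfonate | C=C(OS(=O)(=O)C(F)(F)F)[C@H]1CC=C(CC/C=C(\C)CC/C=C(\C)CCC=C(C)C)CO1 | intermediate
17 | 2-[(2R)-5-homofarnesyl-3,6-dihydro-2H-pyran-2-yl]prop-2-enoic acid | C=C(C(=O)O)[C@H]1CC=C(CC/C=C(\C)CC/C=C(\C)CCC=C(C)C)CO1 | target

**Step count and risks**

Total step count: 9. Longest linear sequence: 9 steps (1 + 2 → 17).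

The three steps most likely to fail:

Step 6 (key step). The lactone may be enolised or silylated unproductively (C-silylation, loss of the alkoxide to a ketene), or the boat transition state next to the quaternary carbon may be slow enough for the ketene acetal to decompose first. The fallback builds the same acid by ring-closing metathesis, with the stereocentre bought instead of transferred. It sets out from 4: Appel bromination (CBr4, PPh3) should give the allylic bromide (5E,9E)-2-(bromomethyl)-6,10,14-trimethylpentadeca-1,5,9,13-tetraene F1. Silver(I) oxide-mediated O-alkylation of methyl (2R)-2-hydroxypent-4-enoate (C=CC[C@@H](O)C(=O)OC) with F1 should give the diene ester methyl (2R)-2-{[(5E,9E)-6,10,14-trimethyl-2-methylidenepentadeca-5,9,13-trien-1-yl]oxy}pent-4-enoate F2 without touching the α-centre. Ring-closing metathesis with the second-generation Grubbs catalyst between the terminal and the 1,1-disubstituted alkene (the trisubstituted chain alkenes react far more slowly) should give methyl (2R)-5-homofarnesyl-3,6-dihydro-2H-pyran-2-carboxylate F3. Hydrolysis with LiOH at 0 °C comes back to the route at 12.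

Step 3. The lithium alkoxide next to the epoxide may slow attack of the ylide at the neopentyl-type CH2, or the intermediate may close to an oxetane instead of eliminating. The fallback removes the alkoxide by protection. It sets out from 5: TBSCl and imidazole should give tert-butyldimethyl{[(2R)-2-homofarnesyloxiran-2-yl]methoxy}silane F4 (same spatial arrangement, descriptor changed by CIP priorities). The ylide homologation on this neutral glycidyl-ether-type epoxide should give (2R,5E,9E)-1-{[tert-butyl(dimethyl)silyl]oxy}-2-ethenyl-6,10,14-trimethylpentadeca-5,9,13-trien-2-ol F5. TBAF comes back to the route at 6.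

Step 8. Enolisation may occur in part toward C2, which would erode the stereocentre or give the tetrasubstituted enol triflate. The fallback avoids any ketone enolate and sets out from 12. Amide coupling with N,O-dimethylhydroxylamine should give (2R)-N-methoxy-N-methyl-5-homofarnesyl-3,6-dihydro-2H-pyran-2-carboxamide F6. DIBAL-H reduction at −78 °C should give (2R)-5-homofarnesyl-3,6-dihydro-2H-pyran-2-carbaldehyde F7. Ohira–Bestmann homologation should give (2R)-2-ethynyl-5-homofarnesyl-3,6-dihydro-2H-pyran F8. Palladium-catalysed Markovnikov hydrocarboxylation of the terminal alkyne (Pd(OAc)2, Xantphos, HCO2H, cat. Ac2O, toluene, 80 °C) comes back to the route at the target 17, bypassing steps 7–9.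

**Further compounds**

F1 | step 6 | (5E,9E)-2-(bromomethyl)-6,10,14-trimethylpentadeca-1,5,9,13-tetraene | C=C(CBr)CC/C=C(\C)CC/C=C(\C)CCC=C(C)C
F2 | step 6 | methyl (2R)-2-{[(5E,9E)-6,10,14-trimethyl-2-methylidenepentadeca-5,9,13-trien-1-yl]oxy}pent-4-enoate | C=CC[C@@H](OCC(=C)CC/C=C(\C)CC/C=C(\C)CCC=C(C)C)C(=O)OC
F3 | step 6 | methyl (2R)-5-homofarnesyl-3,6-dihydro-2H-pyran-2-carboxylate | COC(=O)[C@H]1CC=C(CC/C=C(\C)CC/C=C(\C)CCC=C(C)C)CO1
F4 | step 3 | tert-butyldimethyl{[(2R)-2-homofarnesyloxiran-2-yl]methoxy}silane | CC(C)(C)[Si](C)(C)OC[C@@]1(CC/C=C(\C)CC/C=C(\C)CCC=C(C)C)CO1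
F5 | step 3 | (2R,5E,9E)-1-{[tert-butyl(dimethyl)silyl]oxy}-2-ethenyl-6,10,14-trimethylpentadeca-5,9,13-trien-2-ol | C=C[C@@](O)(CO[Si](C)(C)C(C)(C)C)CC/C=C(\C)CC/C=C(\C)CCC=C(C)C
F6 | step 8 | (2R)-N-methoxy-N-methyl-5-homofarnesyl-3,6-dihydro-2H-pyran-2-carboxamide | CON(C)C(=O)[C@H]1CC=C(CC/C=C(\C)CC/C=C(\C)CCC=C(C)C)CO1
F7 | step 8 | (2R)-5-homofarnesyl-3,6-dihydro-2H-pyran-2-carbaldehyde | O=C[C@H]1CC=C(CC/C=C(\C)CC/C=C(\C)CCC=C(C)C)CO1
F8 | step 8 | (2R)-2-ethynyl-5-homofarnesyl-3,6-dihydro-2H-pyran | C#C[C@H]1CC=C(CC/C=C(\C)CC/C=C(\C)CCC=C(C)C)CO1
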